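## Structural features

Pestalone F is a benzophenone: two benzene rings joined through a single ketone carbon, with no stereocentre. Ring A (C1 ketone, C2 OH, C3 Cl, C4 CH3, C5 H, C6 OCH3) is an orcinol-type unit in which the two oxygens are differentiated and the one chlorine lies between the methyl group and the free hydroxyl. Ring B (C1' ketone, C2' CHO, C3' OH, C4' H, C5' OH, C6' prenyl) is a pentasubstituted, not hexasubstituted, resorcinol, because C4' keeps its hydrogen. All four positions ortho to the ketone are substituted, so the real difficulty is to create this congested aryl–C(=O)–aryl array while placing five different groups on ring B in the right order. The fragile groups are: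
- the formyl group ortho to the diaryl ketone, which is prone to intramolecular hydride-shift lactonisation with base and to condensation with amines;
- the prenyl chain next to the C5' hydroxyl, which acid can close to a chroman;
- the electron-rich phenols.

The key step exploits the fact that the adjacent ring B atoms C1' and C2' each carry a carbonyl carbon. They are read as the two carbons of an alkyne flanked by the aroyl and the formyl group. The remaining atoms C3'–C6', with oxygen at C3' and C5' and the prenyl group at C6', are read as a diene derived from a β-keto ester.

## Logic of the disconnections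

**23 ⇒ 22.** The bond cut is the O–CH2 bond of the methoxymethyl acetal on the C2 oxygen of ring A. This hydroxyl cannot be free earlier, because a phenol ortho to an alkynyl ketone would add to the triple bond and because the acetylide addition needs a base-stable neighbour. Nothing is gained in skeleton, but the last step then touches one acetal only. The forward step must use acid mild enough to leave the prenyl chain and the formyl group alone. The acetal is flanked by chlorine and by the ketone, which should make it unusually labile.

**22 ⇒ 19 + 7.** The bonds cut are C1'–C6' and C2'–C3', which opens ring B. The cut is made here because C1' and C2' bear the two carbonyl groups of a doubly activated alkyne, and C3' to C6' carry exactly the oxygen pattern and the side chain of 7. The gain is large: ring B, its five substituents and the hindered ketone all arrive in one operation from two linear pieces, and no bond is ever made between two crowded arenes. The forward step must orient the nucleophilic terminus of 7 onto the alkyne carbon next to the ketone, must react at the triple bond and not at the formyl C=O, and must aromatise cleanly.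

**19 ⇒ 17.** No skeletal bond is cut; two carbinol C–H bonds are restored. The reason is that 19 is too electrophilic to store, so it is traced to a stable diol and made immediately before use. The forward step needs a neutral oxidant that is removed by filtration.

**17 ⇒ 14 + 15.** The bond cut is the one between the benzylic carbinol carbon and the alkyne carbon. Acetylide addition to an aldehyde is dependable even when both ortho positions are occupied, and 15 brings the three missing carbons with the oxygen already at the terminus. The forward step needs full double deprotonation of 15 with no alkyllithium left over.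

**14 ⇒ 13 ⇒ 11.** The O–CH2 bond of the acetal is cut first. The C2 hydroxyl of 13 is then traced back to an O–CH3 bond, so that both ring A oxygens come from one symmetric dimethoxy pattern. The reason is that the chlorine in 11 itself breaks the symmetry and marks the ether to be cleaved. The forward step must remove only the methyl group that is wedged between chlorine and the formyl-bearing carbon.

**11 ⇒ 10 ⇒ 8.** The C3–Cl bond is cut, then the C1–CHO bond. In 10 the two open ring positions are equivalent, so chlorination poses a question of extent and not of position. The formyl carbon goes in between the two methoxy groups of 8, the site that lithiation selects. The forward steps need stoichiometric control of chlorination and clean ring metalation.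

**7 ⇒ 5 ⇒ 4 ⇒ 1 + 2.** The two O–Si bonds are cut one after the other, then the C4–C5 bond that links the terminal carbon of the keto ester to the prenyl CH2. This takes 7 back to two bulk chemicals. The forward steps need alkylation at the terminal carbon only, and an enol silyl ether geometry that places the side chain on the outside of the diene.

## Other disconnections considered

**Alternative 1:** The cut is the C1–C(=O) bond between ring A and the ketone. In the forward direction fluoride-induced 1,2-elimination of silyl triflate A2 creates a C1–C6 triple bond in ring A. The carboxylate of ring B acid A3 adds through oxygen at C6, and the C1 aryl anion then attacks the ester carbonyl, so the acyl group shifts from oxygen to carbon and gives hydroxy benzophenone A1.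
- In its favour: the two ring A oxygens are differentiated by construction, since C6 emerges as a free hydroxyl ready for methylation while C2 already carries its acetal. On this point it is better than the chosen plan, which relies on a site-selective ether cleavage.
- In its favour: the formyl group travels as a dioxolane to the end, which is safer than handling 19.
- In its favour: the alkoxy group at C2 should direct the carboxylate to C6, so the orientation is well founded.
- Against it: A3 is a fully substituted benzoic acid that needs its own regiocontrolled synthesis, so the main difficulty of ring B is not addressed. A2 needs several further steps.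
- Against it: a carboxylate with two ortho substituents is a weak nucleophile, and the acyl shift must pass through a four-membered transition state at a doubly hindered carbonyl. Simple protonation of the aryl anion, which would stop at O-arylation, is the likely competitor.
- Against it: methylation and removal of four acetal-type groups follow, and the non-chelated ring B acetals need stronger acid than the single acetal of 22.
- Comparison: it is equal in convergence, better in ring A differentiation and aldehyde protection, and clearly worse in step count (roughly twice the eleven steps of the chosen plan).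

**Alternative 2:** The cut removes three bonds of ring A (C1–C2, C2–C3, C5–C6). In the forward direction irradiation of diazoketone A5 triggers Wolff rearrangement, [2+2] addition to methoxyalkyne A6, four-electron ring opening and six-electron closure, to give phenol A4.
- In its favour: every ring A substituent is placed by the mechanism. The hydroxyl at C2 comes from the ketene carbon, the methoxy group at C6 from the alkyne, and chlorine at C3 from the chlorovinyl terminus. This is better than the chosen plan for ring A, and its orientation rests on a stronger polarisation than the aldehyde-versus-ketone preference needed for 19.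
- In its favour: the conditions are neutral.
- Against it: A6 presupposes a completed, fully substituted ring B, so the harder ring is again made by other means.
- Against it: A5 is small and sensitive, the ring closure must engage a chlorine-bearing terminus, and the bulky propargylic substituent of A6 should slow the [2+2] step.
- Against it: the bridging carbon arrives as a protected carbinol, so desilylation, oxidation and removal of three acetal-type groups follow.
- Comparison: both plans are pericyclic benzannulations. This one is the equal or better in regiochemical certainty, but worse in step economy, and it builds the easier ring.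

**Alternative 3:** The cut is the C1'–C2' bond of ring B. In the forward direction Mg(OMe)2 in methanol opens the lactone of pyranone A8. The freed keto ester chain condenses through C2' onto the neighbouring carbonyl of the 1,2-diketone, and dehydration gives resorcylate A7.
- In its favour: nucleophile and electrophile sit in one chain, so there is no orientation problem at all. On this point it is better than the chosen plan.
- In its favour: the conditions are mild, no free ynal is involved, and the C5' hydroxyl emerges differentiated from the C3' oxygen.
- Against it: C2' arrives as a methyl ester. Reducing an ester beside a diaryl ketone is not direct and invites lactone formation, so two or three corrective redox steps are needed before deprotection.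
- Against it: A8 contains a 1,2-diketone next to an enolisable, prenyl-bearing methine. It is laborious to assemble and exposed to retro-Claisen and benzilic-type pathways under methoxide.
- Comparison: it is better in regiochemical certainty and worse in oxidation-level economy and overall length. The chosen plan delivers C2' directly as the aldehyde.

Key step: step 10

Assumption: ring A is started from commercial 3,5-dimethoxytoluene, the dimethyl ether of orcinol, which saves the methylation step. Compound 7 is taken as its (3Z) isomer; the geometry at the ketene acetal is irrelevant because it is erased on aromatisation.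

## Route

Step 1
Reactants: 1 methyl acetoacetate; 2 prenyl bromide (1-bromo-3-methylbut-2-ene)
Product: 4 methyl 7-methyl-3-oxooct-6-enoate, via acetoacetate dianion 3 (not isolated)
Conditions: NaH, THF, 0 °C; n-BuLi, 0 °C; then 2, 0 °C → rt; aq HCl
Reagents that add atoms: none
Why: γ-Alkylation of a β-keto ester dianion; the second deprotonation creates the more basic terminal carbanion, which the allylic bromide alkylates at its primary carbon (SN2) while the α-position stays untouched.

Step 2
Reactants: 4 methyl 7-methyl-3-oxooct-6-enoate
Product: 5 methyl 7-methyl-3-(trimethylsilyloxy)octa-2,6-dienoate (2E/2Z mixture, inconsequential)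
Conditions: TMSCl, Et3N, hexane, rt; filtration
Reagents that add atoms: chlorotrimethylsilane, C[Si](C)(C)Cl
Why: O-Silylation of the enol of a β-keto ester with TMSCl and a tertiary amine, the standard first stage of bis(silyloxy)diene synthesis; the geometry of the enoate is irrelevant because this bond becomes the C2–C3 single bond of the diene.

Step 3
Reactants: 5 methyl 7-methyl-3-(trimethylsilyloxy)octa-2,6-dienoate
Product: 7 (3Z)-1-methoxy-7-methyl-1,3-bis(trimethylsilyloxy)octa-1,3,6-triene, via lithium dienolate 6 (not isolated)
Conditions: LiN(iPr)2 (from iPr2NH, n-BuLi), THF, −78 °C; TMSCl, −78 °C → rt; pentane, filtration, used without chromatography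
Reagents that add atoms: chlorotrimethylsilane, C[Si](C)(C)Cl
Why: Kinetic γ-deprotonation of the silyloxy enoate gives the cross-conjugated dienolate, which TMSCl traps on the ester oxygen, the established second stage for 4-alkyl-1-methoxy-1,3-bis(silyloxy)buta-1,3-dienes. The (3Z) isomer, with the side chain syn to the silyloxy oxygen and pointing out of the diene, is the expected main product.

Step 4
Reactants: 8 3,5-dimethoxytoluene
Product: 10 2,6-dimethoxy-4-methylbenzaldehyde, via 2,6-dimethoxy-4-methylphenyllithium 9 (not isolated)
Conditions: n-BuLi, THF, 0 °C → rt; DMF, 0 °C; aq HCl
Reagents that add atoms: N,N-dimethylformamide, CN(C)C=O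
Why: Directed ortho-metalation; the hydrogen between the two methoxy groups is the most acidic and doubly coordinated site, and the aryllithium is formylated by DMF.

Step 5
Reactants: 10 2,6-dimethoxy-4-methylbenzaldehyde
Product: 11 3-chloro-2,6-dimethoxy-4-methylbenzaldehyde
Conditions: SO2Cl2 (1.0 equiv), CH2Cl2, 0 °C
Reagents that add atoms: sulfuryl chloride, O=S(=O)(Cl)Cl
Why: Electrophilic aromatic chlorination; the two open positions of 10 are equivalent and each is ortho and para to a methoxy group, so only the extent of chlorination has to be controlled, and the first chlorine slows a second substitution.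

Step 6
Reactants: 11 3-chloro-2,6-dimethoxy-4-methylbenzaldehyde
Product: 13 3-chloro-2-hydroxy-6-methoxy-4-methylbenzaldehyde, via dichloroboryl aryloxide chelate 12 (not isolated)
Conditions: BCl3 (1.2 equiv), CH2Cl2, −78 → 0 °C; H2O
Reagents that add atoms: none
Why: Chelation-assisted ether cleavage by BCl3 next to a carbonyl group, which stops after one methyl group because chelate 12 is deactivated. The C2 methoxy group is wedged between chlorine and the formyl-bearing carbon, is twisted out of the ring plane and is the more basic and more strained of the two, so it should be the one cleaved, as is general for 3-substituted 2,6-dimethoxybenzoyl compounds.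

Step 7
Reactants: 13 3-chloro-2-hydroxy-6-methoxy-4-methylbenzaldehyde
Product: 14 3-chloro-6-methoxy-2-(methoxymethoxy)-4-methylbenzaldehyde
Conditions: MOMCl, iPr2NEt, CH2Cl2, 0 °C → reflux
Reagents that add atoms: chloromethyl methyl ether, COCCl
Why: O-Alkylation of the acidic, chlorine-flanked phenol with MOMCl and a hindered amine; the resulting acetal is stable to organolithium reagents, MnO2 and silyl dienes.

Step 8
Reactants: 14 3-chloro-6-methoxy-2-(methoxymethoxy)-4-methylbenzaldehyde; 15 propargyl alcohol
Product: 17 racemic 1-[3-chloro-6-methoxy-2-(methoxymethoxy)-4-methylphenyl]but-2-yne-1,4-diol, via dilithiated propargyl alcohol 16 (not isolated)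
Conditions: 15 (1.6 equiv), n-BuLi (3.2 equiv), THF, −78 → −20 °C; then 14, −78 → 0 °C; H2O
Reagents that add atoms: none
Why: 1,2-Addition of C,O-dilithiated propargyl alcohol to the aldehyde; the ortho oxygen substituents can chelate lithium and the sp-hybridised nucleophile is small enough for an aldehyde with two ortho substituents. The new carbinol centre is formed racemic and is removed in step 9.

Step 9
Reactants: 17 racemic 1-[3-chloro-6-methoxy-2-(methoxymethoxy)-4-methylphenyl]but-2-yne-1,4-diol
Product: 19 4-[3-chloro-6-methoxy-2-(methoxymethoxy)-4-methylphenyl]-4-oxobut-2-ynal, via hydroxy ynone 18 (not isolated)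
Conditions: activated MnO2 (excess), 4 Å molecular sieves, CH2Cl2, rt; filtration through Celite, concentration below 20 °C, used at once
Reagents that add atoms: none
Why: MnO2 oxidises benzylic and propargylic alcohols; the doubly activated secondary carbinol should go first to 18, and the remaining propargylic primary alcohol is then oxidised as is known for 4-hydroxybut-2-ynoates. The neutral, heterogeneous oxidant is filtered off, so the electrophilic product never meets aqueous acid or base.

Step 10
Reactants: 19 4-[3-chloro-6-methoxy-2-(methoxymethoxy)-4-methylphenyl]-4-oxobut-2-ynal; 7 (3Z)-1-methoxy-7-methyl-1,3-bis(trimethylsilyloxy)octa-1,3,6-triene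
Product: 22 O-MOM Pestalone F, 2-[3-chloro-6-methoxy-2-(methoxymethoxy)-4-methylbenzoyl]-4,6-dihydroxy-3-(3-methylbut-2-en-1-yl)benzaldehyde, via cyclohexadiene cycloadduct 20 (not isolated), via aryl bis(trimethylsilyl) ether 21 (not isolated)
Conditions: 7 (1.5 equiv), toluene, −78 → 0 °C; then THF/H2O/AcOH, 0 °C → rt
Reagents that add atoms: none
Why: The reaction is a polar, asynchronous Diels–Alder cycloaddition: the nucleophilic terminus C4 of 7, which carries the prenyl CH2, bonds to the alkyne carbon that is beta to the formyl group and alpha to the ketone (future C1'), and the ketene acetal carbon then bonds to the formyl-bearing carbon (future C2'), forming C1'–C6' and C2'–C3' and giving 20. The closest known reaction type is the benzannulation of 1-alkoxy-1,3-bis(silyloxy)buta-1,3-dienes with acetylenic aldehydes, ketones and esters, in which the adduct aromatises by loss of the alkoxy group as alcohol. Ring B is closed as a six-membered carbocycle by intermolecular [4+2] union of the four diene carbons with the two alkyne carbons, so no separate cyclisation is required. Loss of methanol across C3' and C6' gives 21, and the dilute acetic acid work-up hydrolyses both aryl O–Si bonds while sparing the acetal on ring A. The two sp3 centres of 20 are erased on aromatisation, so no stereocontrol is needed, and any (3E) diene can reach the same arene through the stepwise Michael-then-ring-closure variant. The regioselectivity needed is orientation by the aldehyde: the unhindered formyl group is the stronger acceptor, and the aryl ketone is twisted by its two ortho oxygen substituents, which lie over both faces of the alkyne π-bond conjugated with the ketone and screen a ketone-directed approach, while the orthogonal π-bond conjugated with the formyl group stays open. The chemoselectivity needed is attack at C≡C and not at the formyl C=O; the absence of any Lewis acid and the low temperature keep uncatalysed carbonyl addition slow relative to addition to the doubly activated alkyne. Because the alkyne is linear, the crowding of four ortho substituents around the ketone builds up only as the ring forms.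

Step 11
Reactants: 22 O-MOM Pestalone F
Product: 23 Pestalone F, 2-(3-chloro-2-hydroxy-6-methoxy-4-methylbenzoyl)-4,6-dihydroxy-3-(3-methylbut-2-en-1-yl)benzaldehyde
Conditions: 2 M aq HCl, THF, 0 °C → rt
Reagents that add atoms: none
Why: Acid-catalysed hydrolysis of the aryl methoxymethyl acetal. This ether is flanked by chlorine and by the ketone-bearing carbon and releases a phenol that hydrogen-bonds to the ketone, so it should cleave under conditions mild enough to leave the prenyl chain and the formyl group untouched.

## Compound list

1 | methyl acetoacetate | COC(=O)CC(C)=O | starting material
2 | prenyl bromide (1-bromo-3-methylbut-2-ene) | CC(C)=CCBr | starting material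
3 | methyl acetoacetate dianion, sodium lithium salt | [Na+].[Li+].COC([O-])=CC([O-])=C | intermediate (not isolated)
4 | methyl 7-methyl-3-oxooct-6-enoate | COC(=O)CC(=O)CCC=C(C)C | intermediate
5 | methyl 7-methyl-3-(trimethylsilyloxy)octa-2,6-dienoate (2E/2Z mixture) | COC(=O)C=C(O[Si](C)(C)C)CCC=C(C)C | intermediate
6 | lithium dienolate of 5 | [Li+].COC([O-])=C/C(O[Si](C)(C)C)=C/CC=C(C)C | intermediate (not isolated)
7 | (3Z)-1-methoxy-7-methyl-1,3-bis(trimethylsilyloxy)octa-1,3,6-triene | COC(O[Si](C)(C)C)=C/C(O[Si](C)(C)C)=C/CC=C(C)C | intermediate
8 | 3,5-dimethoxytoluene | COc1cc(C)cc(OC)c1 | starting material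
9 | 2,6-dimethoxy-4-methylphenyllithium | [Li]c1c(OC)cc(C)cc1OC | intermediate (not isolated)
10 | 2,6-dimethoxy-4-methylbenzaldehyde | COc1cc(C)cc(OC)c1C=O | intermediate
11 | 3-chloro-2,6-dimethoxy-4-methylbenzaldehyde | COc1cc(C)c(Cl)c(OC)c1C=O | intermediate
12 | dichloroboryl aryloxide chelate of 13 | COc1cc(C)c(Cl)c(OB(Cl)Cl)c1C=O | intermediate (not isolated)
13 | 3-chloro-2-hydroxy-6-methoxy-4-methylbenzaldehyde | COc1cc(C)c(Cl)c(O)c1C=O | intermediate
14 | 3-chloro-6-methoxy-2-(methoxymethoxy)-4-methylbenzaldehyde | COc1cc(C)c(Cl)c(OCOC)c1C=O | intermediate
15 | propargyl alcohol | C#CCO | starting material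
16 | dilithiated propargyl alcohol | [Li]C#CCO[Li] | intermediate (not isolated)
17 | racemic 1-[3-chloro-6-methoxy-2-(methoxymethoxy)-4-methylphenyl]but-2-yne-1,4-diol | COc1cc(C)c(Cl)c(OCOC)c1C(O)C#CCO | intermediate
18 | 1-[3-chloro-6-methoxy-2-(methoxymethoxy)-4-methylphenyl]-4-hydroxybut-2-yn-1-one | COc1cc(C)c(Cl)c(OCOC)c1C(=O)C#CCO | intermediate (not isolated)
19 | 4-[3-chloro-6-methoxy-2-(methoxymethoxy)-4-methylphenyl]-4-oxobut-2-ynal | COc1cc(C)c(Cl)c(OCOC)c1C(=O)C#CC=O | intermediate
20 | cyclohexa-1,4-diene cycloadduct (mixture of diastereomers, racemic) | COc1cc(C)c(Cl)c(OCOC)c1C(=O)C1=C(C=O)C(OC)(O[Si](C)(C)C)C=C(O[Si](C)(C)C)C1CC=C(C)C | intermediate (not isolated)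
21 | bis(trimethylsilyl) ether of 22 | COc1cc(C)c(Cl)c(OCOC)c1C(=O)c1c(C=O)c(O[Si](C)(C)C)cc(O[Si](C)(C)C)c1CC=C(C)C | intermediate (not isolated)
22 | O-MOM Pestalone F | COc1cc(C)c(Cl)c(OCOC)c1C(=O)c1c(C=O)c(O)cc(O)c1CC=C(C)C | intermediate
23 | Pestalone F | COc1cc(C)c(Cl)c(O)c1C(=O)c1c(C=O)c(O)cc(O)c1CC=C(C)C | target

## Step count and least certain steps

Total: 11 steps (3 to diene 7, 6 to ynal 19, 2 after convergence). Longest linear sequence: 8 steps (steps 4 to 11, from 8).

**Step 10 (key step).** The most likely failure is loss of regiocontrol: the diene may be oriented by the ketone instead of the aldehyde, because the two acceptors differ only moderately and the substituted diene terminus must bond to the more encumbered alkyne carbon. Carbonyl addition at the formyl group and decay of 19 before cycloaddition are the other hazards. The fallback keeps diene 7 but uses a dienophile with a single acceptor and joins the rings by organolithium addition; it sets out from 7 and 14 and returns at 23.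
- Diene 7 is combined with methyl 3-bromopropiolate F1 (from methyl propiolate, N-bromosuccinimide and catalytic AgNO3).
- Aromatisation as in step 10 should give methyl 2-bromo-4,6-dihydroxy-3-(3-methylbut-2-en-1-yl)benzoate F2.
- NaH and MOMCl give the bis(methoxymethyl) ether F3.
- iBu2AlH reduces the ester to [2-bromo-4,6-bis(methoxymethoxy)-3-(3-methylbut-2-en-1-yl)phenyl]methanol F4.
- n-BuLi (2.2 equiv) forms the alkoxide and exchanges bromine for lithium, and the aryllithium adds to aldehyde 14 to give the racemic diaryl carbinol diol F5.
- Twofold Swern oxidation gives the tris(methoxymethyl) keto aldehyde F6.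
- Aqueous HCl in THF removes the three acetals and reaches 23.

**Step 6.** The most likely failure is loss of site selectivity, with cleavage of the less hindered methoxy group or of both, since both ethers can chelate boron. The fallback changes the order of events; it sets out from 10 and returns at 13.
- BCl3 is applied to symmetric 10, where no site question exists, to give 2-hydroxy-6-methoxy-4-methylbenzaldehyde F7.
- Chlorine is then introduced ortho to the free hydroxyl with SO2Cl2 and a catalytic secondary amine in toluene, to give 13.

**Step 9.** The most likely failures are stalling at the hydroxy ynone stage, because the second alcohol is attached to an electron-poor alkyne, and loss of the product by adsorption, hydration or oligomerisation on long exposure to the oxidant. The fallback separates the two oxidations; it sets out from 14 and returns at 19.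
- Aldehyde 14 is treated with the lithium acetylide of tert-butyldimethyl(prop-2-yn-1-yloxy)silane to give the silyl-protected carbinol F8.
- MnO2 oxidises the only free alcohol, giving the silyloxy ynone F9.
- HF·pyridine in THF removes the silyl group and gives 18, now isolated.
- Dess–Martin periodinane oxidises the single primary alcohol to 19, which is filtered and used at once.

**Step 11.** The most likely failure is acid-promoted closure of the prenyl chain onto the C5' hydroxyl, or hemiacetal chemistry at the formyl group, if the acetal proves slower to hydrolyse than expected. The fallback replaces the acid-labile group by one removed under neutral conditions; it sets out from 13 and returns at 23.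
- Phenol 13 is allylated (allyl bromide, K2CO3, acetone) to give 2-(allyloxy)-3-chloro-6-methoxy-4-methylbenzaldehyde F10.
- Steps 8 to 10 are repeated to give allyl diol F11, allyl ynal F12 and O-allyl Pestalone F F13.
- Pd(PPh3)4 (zerovalent palladium, catalytic) with PhSiH3 in CH2Cl2 removes the allyl group and gives 23.

## Further compounds

F1 | step 10 | methyl 3-bromopropiolate | COC(=O)C#CBr
F2 | step 10 | methyl 2-bromo-4,6-dihydroxy-3-(3-methylbut-2-en-1-yl)benzoate | COC(=O)c1c(O)cc(O)c(CC=C(C)C)c1Br
F3 | step 10 | methyl 2-bromo-4,6-bis(methoxymethoxy)-3-(3-methylbut-2-en-1-yl)benzoate | COC(=O)c1c(OCOC)cc(OCOC)c(CC=C(C)C)c1Br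
F4 | step 10 | [2-bromo-4,6-bis(methoxymethoxy)-3-(3-methylbut-2-en-1-yl)phenyl]methanol | OCc1c(OCOC)cc(OCOC)c(CC=C(C)C)c1Br
F5 | step 10 | racemic [3-chloro-6-methoxy-2-(methoxymethoxy)-4-methylphenyl][2-(hydroxymethyl)-3,5-bis(methoxymethoxy)-6-(3-methylbut-2-en-1-yl)phenyl]methanol | COc1cc(C)c(Cl)c(OCOC)c1C(O)c1c(CO)c(OCOC)cc(OCOC)c1CC=C(C)C
F6 | step 10 | tris(methoxymethyl) ether of Pestalone F | COc1cc(C)c(Cl)c(OCOC)c1C(=O)c1c(C=O)c(OCOC)cc(OCOC)c1CC=C(C)C
F7 | step 6 | 2-hydroxy-6-methoxy-4-methylbenzaldehyde | COc1cc(C)cc(O)c1C=O
F8 | step 9 | racemic 4-(tert-butyldimethylsilyloxy)-1-[3-chloro-6-methoxy-2-(methoxymethoxy)-4-methylphenyl]but-2-yn-1-ol | COc1cc(C)c(Cl)c(OCOC)c1C(O)C#CCO[Si](C)(C)C(C)(C)C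
F9 | step 9 | 4-(tert-butyldimethylsilyloxy)-1-[3-chloro-6-methoxy-2-(methoxymethoxy)-4-methylphenyl]but-2-yn-1-one | COc1cc(C)c(Cl)c(OCOC)c1C(=O)C#CCO[Si](C)(C)C(C)(C)C
F10 | step 11 | 2-(allyloxy)-3-chloro-6-methoxy-4-methylbenzaldehyde | COc1cc(C)c(Cl)c(OCC=C)c1C=O
F11 | step 11 | racemic 1-[2-(allyloxy)-3-chloro-6-methoxy-4-methylphenyl]but-2-yne-1,4-diol | COc1cc(C)c(Cl)c(OCC=C)c1C(O)C#CCO
F12 | step 11 | 4-[2-(allyloxy)-3-chloro-6-methoxy-4-methylphenyl]-4-oxobut-2-ynal | COc1cc(C)c(Cl)c(OCC=C)c1C(=O)C#CC=O
F13 | step 11 | O-allyl Pestalone F | COc1cc(C)c(Cl)c(OCC=C)c1C(=O)c1c(C=O)c(O)cc(O)c1CC=C(C)C
A1 | alternative 1 | ortho-hydroxy benzophenone with free C6 phenol | Oc1cc(C)c(Cl)c(OCOC)c1C(=O)c1c(C2OCCO2)c(OCOC)cc(OCOC)c1CC=C(C)C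
A2 | alternative 1 | 4-chloro-3-(methoxymethoxy)-5-methyl-2-(trimethylsilyl)phenyl trifluoromethanesulfonate | COCOc1c(Cl)c(C)cc(OS(=O)(=O)C(F)(F)F)c1[Si](C)(C)C
A3 | alternative 1 | 2-(1,3-dioxolan-2-yl)-3,5-bis(methoxymethoxy)-6-(3-methylbut-2-en-1-yl)benzoic acid | OC(=O)c1c(C2OCCO2)c(OCOC)cc(OCOC)c1CC=C(C)C
A4 | alternative 2 | racemic ring A phenol with silyl-protected bridging carbinol | COc1cc(C)c(Cl)c(O)c1C(O[Si](C)(C)C(C)(C)C)c1c(C2OCCO2)c(OCOC)cc(OCOC)c1CC=C(C)C
A5 | alternative 2 | (E)-4-chloro-1-diazo-3-methylbut-3-en-2-one | [N-]=[N+]=CC(=O)/C(C)=C/Cl
A6 | alternative 2 | racemic silyl-protected 3-methoxypropargylic carbinol carrying ring B | COC#CC(O[Si](C)(C)C(C)(C)C)c1c(C2OCCO2)c(OCOC)cc(OCOC)c1CC=C(C)C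
A7 | alternative 3 | methyl resorcylate benzophenone | COC(=O)c1c(OCOC)cc(O)c(CC=C(C)C)c1C(=O)c1c(OC)cc(C)c(Cl)c1OCOC
A8 | alternative 3 | racemic 4-(methoxymethoxy)-2-pyranone with 6-side chain bearing the prenyl methine and the aryl 1,2-diketone | O=C1C=C(OCOC)C=C(O1)C(CC=C(C)C)C(=O)C(=O)c1c(OC)cc(C)c(Cl)c1OCOC
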